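**Retrosynthetic overview**

1. Feature: the carbons of ring A are numbered 1 to 6 (carbon 1 CO2H, carbon 2 2-oxoheptyl, carbon 3 O-aryl, carbon 4 OH, carbon 5 H, carbon 6 OH). The hydroxyls on carbons 4 and 6 flank the C–H of carbon 5 in a 1,3-relationship next to the carboxyl on carbon 1, so ring A is the dehydro form of a 4-carboxycyclohexane-1,3-dione and is built saturated, then aromatised late.
2. Key disconnection: the bond between ring A carbons 1 and 2 (Michael) and the bond between carbons 5 and 6 (Claisen), between di-tert-butyl malonate and an α-aryloxy enone that supplies carbons 2 to 5, with the side-chain ketone masked as a dioxolane.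
3. Enone: the double bond between the future ring A carbons 2 and 3 by Horner–Wadsworth–Emmons olefination of a ketal aldehyde with an α-aryloxy β-ketophosphonate; the ether bond at carbon 3 by rhodium carbenoid O–H insertion into the 8-hydroxyisocoumarin.
4. Isocoumarin (benzo ring B, pyranone ring C) from methyl 2,4-dimethoxy-6-methylbenzoate by lateral lithiation/acylation, enol lactonisation and peri-selective demethylation.
5. Ring order: ring C (step 2), then ring A (step 8), aromatised in step 9 and unmasked in step 10.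

Key step: step 8

**Remarks on the chemistry**

- N-Methoxy-N-methylhexanamide is taken as a catalogue compound (otherwise one step from hexanoyl chloride and N,O-dimethylhydroxylamine hydrochloride).
- The target is achiral. The sp3 centres that appear on the way are racemic and uncontrolled, and all ring A centres vanish on aromatisation, so one relative configuration is drawn where needed.
- The enone geometry is drawn Z (expected major); either isomer serves, because the double bond becomes sp3 in the key step.

**Route**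

Step 1
Reactants: 1 methyl 2,4-dimethoxy-6-methylbenzoate; 2 N-methoxy-N-methylhexanamide
Product: 3 methyl 2,4-dimethoxy-6-(2-oxoheptyl)benzoate
Conditions: LiN(iPr)2 (1.2 equiv), THF, −78 °C; then 2, −78 → 0 °C; aq. HCl
Reagents that add atoms: none
Why: Lateral (benzylic) lithiation of the ortho-toluate gives a stabilised benzylic anion, and its acylation by the Weinreb amide stops at the ketone because the chelated tetrahedral adduct survives until work-up (lateral lithiation/Weinreb ketone synthesis).

Step 2
Reactants: 3 methyl 2,4-dimethoxy-6-(2-oxoheptyl)benzoate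
Product: 4 6,8-dimethoxy-3-pentyl-1H-isochromen-1-one
Conditions: TsOH·H2O (0.2 equiv), PhMe, reflux, slow distillation of MeOH
Reagents that add atoms: none
Why: Acid-catalysed enol lactonisation (the ketone enol oxygen attacks the neighbouring ester) closes ring C and should be driven by removal of methanol and by the conjugation gained in the isocoumarin.

Step 3
Reactants: 4 6,8-dimethoxy-3-pentyl-1H-isochromen-1-one
Product: 5 8-hydroxy-6-methoxy-3-pentyl-1H-isochromen-1-one
Conditions: BCl3 (1.5 equiv), CH2Cl2, −78 → 0 °C; H2O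
Reagents that add atoms: none
Why: BCl3 chelates between the lactone carbonyl and the peri 8-methoxy oxygen, so chloride should cleave only that methyl ether and leave the 6-methoxy group (chelation-controlled selective demethylation).

Step 4
Reactants: 5 8-hydroxy-6-methoxy-3-pentyl-1H-isochromen-1-one; 6 dimethyl (1-diazo-2-oxopropyl)phosphonate
Product: 7 dimethyl {1-[(6-methoxy-1-oxo-3-pentyl-1H-isochromen-8-yl)oxy]-2-oxopropyl}phosphonate (racemic)
Conditions: Rh2(OAc)4 (2 mol %), PhMe, 80 °C, slow addition of 6 (1.5 equiv)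
Reagents that add atoms: none
Why: The electrophilic rhodium carbenoid is captured by the phenol oxygen and the oxonium ylide collapses by proton transfer (carbenoid O–H insertion), which should form the alkyl aryl ether under neutral conditions without having to alkylate the weakly nucleophilic chelated phenoxide.

Step 5
Reactants: 8 methyl 3-oxooctanoate
Product: 9 methyl 2-(2-pentyl-1,3-dioxolan-2-yl)acetate
Conditions: HOCH2CH2OH (3 equiv), TsOH·H2O (cat.), PhH, reflux, Dean–Stark
Reagents that add atoms: ethylene glycol, OCCO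
Why: Acid-catalysed ketalisation with azeotropic removal of water should protect the ketone selectively, since the ester carbonyl does not form a dioxolane under these conditions.

Step 6
Reactants: 9 methyl 2-(2-pentyl-1,3-dioxolan-2-yl)acetate
Product: 10 2-(2-pentyl-1,3-dioxolan-2-yl)acetaldehyde
Conditions: iBu2AlH (1.05 equiv), CH2Cl2, −78 °C; MeOH, then aq. KNaC4H4O6
Reagents that add atoms: none
Why: At −78 °C the aluminium hemiacetal, held by chelation to a dioxolane oxygen, should persist until work-up, so the ester is reduced only to the aldehyde (iBu2AlH half-reduction).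

Step 7
Reactants: 7 dimethyl {1-[(6-methoxy-1-oxo-3-pentyl-1H-isochromen-8-yl)oxy]-2-oxopropyl}phosphonate; 10 2-(2-pentyl-1,3-dioxolan-2-yl)acetaldehyde
Product: 11 (Z)-3-[(6-methoxy-1-oxo-3-pentyl-1H-isochromen-8-yl)oxy]-5-(2-pentyl-1,3-dioxolan-2-yl)pent-3-en-2-one
Conditions: LiCl (1.5 equiv), iPr2NEt (1.3 equiv), MeCN, 0 °C → rt
Reagents that add atoms: none
Why: Horner–Wadsworth–Emmons olefination under Masamune–Roush conditions, in which the acidic α-aryloxy β-ketophosphonate is deprotonated by the amine in the presence of lithium ion, so the base-sensitive β-ketal aldehyde should not be enolised, with the acetyl group expected trans to the new substituent (Z).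

Step 8
Reactants: 11 (Z)-3-[(6-methoxy-1-oxo-3-pentyl-1H-isochromen-8-yl)oxy]-5-(2-pentyl-1,3-dioxolan-2-yl)pent-3-en-2-one; 12 di-tert-butyl malonate
Product: 14 tert-butyl 3-[(6-methoxy-1-oxo-3-pentyl-1H-isochromen-8-yl)oxy]-4,6-dioxo-2-[(2-pentyl-1,3-dioxolan-2-yl)methyl]cyclohexane-1-carboxylate (racemic; all-trans isomer drawn; exists largely as enol), via Michael adduct 13 (not isolated)
Conditions: 12 (1.3 equiv), NaH (1.1 equiv), THF, 0 °C; then 11, tBuOH (0.2 equiv), rt → 60 °C; cold 1 M HCl to pH 3–4
Reagents that add atoms: none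
Why: The sodium malonate adds 1,4 to the enone at ring A carbon 2 (forming the bond between carbons 1 and 2), proton transfer relays the carbon 3 enolate to the methyl ketone enolate, and its carbon (ring A carbon 5) attacks one tert-butyl ester (forming the bond between carbons 5 and 6) with loss of tert-butoxide, which is consumed at once by the acidic dione and pulls the sequence forward. The closest known reaction is the classical malonate–enone Michael–Claisen annulation to 4-alkoxycarbonylcyclohexane-1,3-diones used for olivetol and orsellinate precursors. Ring A closes by a 6-exo-trig acyl substitution (Claisen/Dieckmann type). The three new sp3 centres at ring A carbons 1, 2 and 3 are not controlled; those at carbons 1 and 3 are epimerisable, so the all-trans isomer should prevail, and all three are erased in step 9. The step needs 1,4-addition in preference to 1,2-addition and γ-deprotonation, retention of the aryloxy group and survival of the lactone; these are secured by the soft, weakly basic malonate anion, by the lack of an acidic hydrogen β to the ether oxygen (the hydrogen on carbon 2 is not activated, so the phenoxide has no E1cB exit) and by the absence of free alkoxide. Attack of the transient carbon 3 enolate on the peri lactone carbonyl would give a non-enolisable β-diketone with a quaternary centre and should therefore be reversible.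

Step 9
Reactants: 14 tert-butyl 3-[(6-methoxy-1-oxo-3-pentyl-1H-isochromen-8-yl)oxy]-4,6-dioxo-2-[(2-pentyl-1,3-dioxolan-2-yl)methyl]cyclohexane-1-carboxylate
Product: 15 tert-butyl 4,6-dihydroxy-3-[(6-methoxy-1-oxo-3-pentyl-1H-isochromen-8-yl)oxy]-2-[(2-pentyl-1,3-dioxolan-2-yl)methyl]benzoate
Conditions: DDQ (1.1 equiv), dry 1,4-dioxane, rt → 50 °C
Reagents that add atoms: none
Why: DDQ should abstract hydride from the allylic C–H at ring A carbon 2 of the β-keto ester enol and the resulting cyclohexenedione tautomerises to the resorcylate (quinone dehydrogenation/oxidative aromatisation), which removes all three ring A stereocentres.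

Step 10
Reactants: 15 tert-butyl 4,6-dihydroxy-3-[(6-methoxy-1-oxo-3-pentyl-1H-isochromen-8-yl)oxy]-2-[(2-pentyl-1,3-dioxolan-2-yl)methyl]benzoate
Product: 16 β-collatolic acid, 4,6-dihydroxy-3-[(6-methoxy-1-oxo-3-pentyl-1H-isochromen-8-yl)oxy]-2-(2-oxoheptyl)benzoic acid
Conditions: TFA/CH2Cl2/H2O (10:10:1), 0 °C → rt
Reagents that add atoms: water, O
Why: Acidolysis should cleave the tert-butyl ester through the tert-butyl cation and hydrolyse the dioxolane in one operation, while the water and low temperature keep the keto acid from enol-lactonising, trap the cation away from the electron-rich ring A and avoid decarboxylation of the resorcylic acid.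

**Compound list**

1 | methyl 2,4-dimethoxy-6-methylbenzoate | COC(=O)c1c(C)cc(OC)cc1OC | starting material
2 | N-methoxy-N-methylhexanamide | CCCCCC(=O)N(C)OC | starting material
3 | methyl 2,4-dimethoxy-6-(2-oxoheptyl)benzoate | COC(=O)c1c(CC(=O)CCCCC)cc(OC)cc1OC | intermediate
4 | 6,8-dimethoxy-3-pentyl-1H-isochromen-1-one | COc1cc(OC)c2c(=O)oc(CCCCC)cc2c1 | intermediate
5 | 8-hydroxy-6-methoxy-3-pentyl-1H-isochromen-1-one | COc1cc(O)c2c(=O)oc(CCCCC)cc2c1 | intermediate
6 | dimethyl (1-diazo-2-oxopropyl)phosphonate | COP(=O)(OC)C(=[N+]=[N-])C(C)=O | starting material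
7 | dimethyl {1-[(6-methoxy-1-oxo-3-pentyl-1H-isochromen-8-yl)oxy]-2-oxopropyl}phosphonate (racemic) | COP(=O)(OC)C(Oc1cc(OC)cc2cc(CCCCC)oc(=O)c12)C(C)=O | intermediate
8 | methyl 3-oxooctanoate | CCCCCC(=O)CC(=O)OC | starting material
9 | methyl 2-(2-pentyl-1,3-dioxolan-2-yl)acetate | CCCCCC1(CC(=O)OC)OCCO1 | intermediate
10 | 2-(2-pentyl-1,3-dioxolan-2-yl)acetaldehyde | CCCCCC1(CC=O)OCCO1 | intermediate
11 | (Z)-3-[(6-methoxy-1-oxo-3-pentyl-1H-isochromen-8-yl)oxy]-5-(2-pentyl-1,3-dioxolan-2-yl)pent-3-en-2-one | CC(=O)/C(Oc1cc(OC)cc2cc(CCCCC)oc(=O)c12)=C/CC1(CCCCC)OCCO1 | intermediate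
12 | di-tert-butyl malonate | CC(C)(C)OC(=O)CC(=O)OC(C)(C)C | starting material
13 | di-tert-butyl 2-{3-[(6-methoxy-1-oxo-3-pentyl-1H-isochromen-8-yl)oxy]-4-oxo-1-(2-pentyl-1,3-dioxolan-2-yl)pentan-2-yl}propanedioate (racemic; one diastereomer drawn; not isolated) | CC(=O)[C@H](Oc1cc(OC)cc2cc(CCCCC)oc(=O)c12)[C@@H](CC3(CCCCC)OCCO3)C(C(=O)OC(C)(C)C)C(=O)OC(C)(C)C | intermediate
14 | tert-butyl 3-[(6-methoxy-1-oxo-3-pentyl-1H-isochromen-8-yl)oxy]-4,6-dioxo-2-[(2-pentyl-1,3-dioxolan-2-yl)methyl]cyclohexane-1-carboxylate (racemic; all-trans isomer drawn) | O=C1CC(=O)[C@H](Oc2cc(OC)cc3cc(CCCCC)oc(=O)c23)[C@@H](CC2(CCCCC)OCCO2)[C@@H]1C(=O)OC(C)(C)C | intermediate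
15 | tert-butyl 4,6-dihydroxy-3-[(6-methoxy-1-oxo-3-pentyl-1H-isochromen-8-yl)oxy]-2-[(2-pentyl-1,3-dioxolan-2-yl)methyl]benzoate | CCCCCC1(Cc2c(Oc3cc(OC)cc4cc(CCCCC)oc(=O)c34)c(O)cc(O)c2C(=O)OC(C)(C)C)OCCO1 | intermediate
16 | β-collatolic acid | CCCCCC(=O)Cc1c(Oc2cc(OC)cc3cc(CCCCC)oc(=O)c23)c(O)cc(O)c1C(=O)O | target

**Step count**

Total: 10 steps. Longest linear sequence: 8 steps (steps 1, 2, 3, 4, 7, 8, 9, 10 from compound 1); the aldehyde branch (steps 5 and 6) joins at step 7.

**Steps most likely to fail**

1. Step 8 (key annulation).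
What may go wrong: conjugate addition to the donor-substituted, β-substituted enone and acyl substitution at the hindered tert-butyl ester may both be slow. Retro-Michael cleavage, γ-deprotonation with opening of the dioxolane, or attack of the carbon 3 enolate on the peri lactone carbonyl could then compete.
Fallback (exchange of the partners, with closure on an unhindered methyl ester): it sets out from phenol 5 and aldehyde 10 and returns to the route at dione 14. Trimethyl phosphonoacetate is converted by Regitz diazo transfer (4-acetamidobenzenesulfonyl azide, DBU, MeCN) into methyl 2-diazo-2-(dimethoxyphosphoryl)acetate F1. Rh2(OAc)4-catalysed O–H insertion of F1 with 5 (PhMe, 80 °C) should give methyl 2-(dimethoxyphosphoryl)-2-[(6-methoxy-1-oxo-3-pentyl-1H-isochromen-8-yl)oxy]acetate F2. Horner–Wadsworth–Emmons reaction of F2 with 10 (LiCl, iPr2NEt, MeCN) should give methyl (Z)-2-[(6-methoxy-1-oxo-3-pentyl-1H-isochromen-8-yl)oxy]-4-(2-pentyl-1,3-dioxolan-2-yl)but-2-enoate F3. The sodium enolate of tert-butyl acetoacetate (NaH, THF, rt → 60 °C) then adds through its α-carbon (the future ring A carbon 1) to the β-carbon of the enoate (ring A carbon 2), giving the open adduct 1-tert-butyl 5-methyl 2-acetyl-4-[(6-methoxy-1-oxo-3-pentyl-1H-isochromen-8-yl)oxy]-3-[(2-pentyl-1,3-dioxolan-2-yl)methyl]pentanedioate F4 in the flask. Its acetyl methyl (ring A carbon 5) closes on the methyl ester carbonyl (ring A carbon 4) to give 14; this is the classical acetoacetate–enoate Michael–Claisen route to the same dione.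

2. Step 9 (dehydrogenation).
What may go wrong: the nucleophilic ring A carbon 5 or the enol oxygen of the free dione may add covalently to the quinone instead of transferring hydride, or the oxidation may stall or overrun.
Fallback (aromatisation through a silylated cyclohexadiene): it sets out from 14 and returns at 15. Double O-silylation of 14 (TBSOTf, Et3N, CH2Cl2, 0 °C) should give tert-butyl 2,4-bis[(tert-butyldimethylsilyl)oxy]-5-[(6-methoxy-1-oxo-3-pentyl-1H-isochromen-8-yl)oxy]-6-[(2-pentyl-1,3-dioxolan-2-yl)methyl]cyclohexa-1,3-diene-1-carboxylate F5, a diene with no free enol left to add to an oxidant. Dehydrogenation of the two remaining sp3 ring carbons (DDQ, 2,6-lutidine, PhH, rt) should give tert-butyl 4,6-bis[(tert-butyldimethylsilyl)oxy]-3-[(6-methoxy-1-oxo-3-pentyl-1H-isochromen-8-yl)oxy]-2-[(2-pentyl-1,3-dioxolan-2-yl)methyl]benzoate F6. Desilylation of F6 (Bu4NF buffered with AcOH, THF, 0 °C) gives 15.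

3. Step 4 (O–H insertion).
What may go wrong: the peri hydroxyl is hydrogen-bonded to the lactone carbonyl and weakly nucleophilic. The carbenoid may be diverted to cyclopropanation of the 3,4-double bond of the pyranone ring, carbonyl ylide formation at the lactone, carbene dimerisation or insertion into adventitious water.
Fallback (ether formation by epoxide opening, with no phosphonate): it sets out from aldehyde 10 and phenol 5 and returns at enone 11, so steps 4 and 7 are both bypassed. Wittig reaction of 10 with Ph3P=CHCOCH3 (CH2Cl2, rt) should give (E)-5-(2-pentyl-1,3-dioxolan-2-yl)pent-3-en-2-one F7. Weitz–Scheffer epoxidation of F7 (H2O2, NaOH, MeOH, 0 °C) gives trans-1-{3-[(2-pentyl-1,3-dioxolan-2-yl)methyl]oxiran-2-yl}ethan-1-one F8. The phenoxide of 5 (Cs2CO3, DMF, 60 °C) should open F8 at the carbonyl-activated α-carbon to give 4-hydroxy-3-[(6-methoxy-1-oxo-3-pentyl-1H-isochromen-8-yl)oxy]-5-(2-pentyl-1,3-dioxolan-2-yl)pentan-2-one F9. F9 loses water in the same flask (or after mesylation with MsCl, Et3N) to give 11, the known epoxy ketone route to α-aryloxy enones.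

**Further compounds**

F1 | step 8 | methyl 2-diazo-2-(dimethoxyphosphoryl)acetate | COC(=O)C(=[N+]=[N-])P(=O)(OC)OC
F2 | step 8 | methyl 2-(dimethoxyphosphoryl)-2-[(6-methoxy-1-oxo-3-pentyl-1H-isochromen-8-yl)oxy]acetate (racemic) | COC(=O)C(Oc1cc(OC)cc2cc(CCCCC)oc(=O)c12)P(=O)(OC)OC
F3 | step 8 | methyl (Z)-2-[(6-methoxy-1-oxo-3-pentyl-1H-isochromen-8-yl)oxy]-4-(2-pentyl-1,3-dioxolan-2-yl)but-2-enoate | COC(=O)/C(Oc1cc(OC)cc2cc(CCCCC)oc(=O)c12)=C/CC1(CCCCC)OCCO1
F4 | step 8 | 1-tert-butyl 5-methyl 2-acetyl-4-[(6-methoxy-1-oxo-3-pentyl-1H-isochromen-8-yl)oxy]-3-[(2-pentyl-1,3-dioxolan-2-yl)methyl]pentanedioate (diastereomer mixture, not isolated) | CC(=O)C(C(=O)OC(C)(C)C)C(CC1(CCCCC)OCCO1)C(Oc2cc(OC)cc3cc(CCCCC)oc(=O)c23)C(=O)OC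
F5 | step 9 | tert-butyl 2,4-bis[(tert-butyldimethylsilyl)oxy]-5-[(6-methoxy-1-oxo-3-pentyl-1H-isochromen-8-yl)oxy]-6-[(2-pentyl-1,3-dioxolan-2-yl)methyl]cyclohexa-1,3-diene-1-carboxylate (racemic, 5,6-trans drawn) | CC(C)(C)OC(=O)C1=C(O[Si](C)(C)C(C)(C)C)C=C(O[Si](C)(C)C(C)(C)C)[C@H](Oc2cc(OC)cc3cc(CCCCC)oc(=O)c23)[C@H]1CC1(CCCCC)OCCO1
F6 | step 9 | tert-butyl 4,6-bis[(tert-butyldimethylsilyl)oxy]-3-[(6-methoxy-1-oxo-3-pentyl-1H-isochromen-8-yl)oxy]-2-[(2-pentyl-1,3-dioxolan-2-yl)methyl]benzoate | CCCCCC1(Cc2c(Oc3cc(OC)cc4cc(CCCCC)oc(=O)c34)c(O[Si](C)(C)C(C)(C)C)cc(O[Si](C)(C)C(C)(C)C)c2C(=O)OC(C)(C)C)OCCO1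
F7 | step 4 | (E)-5-(2-pentyl-1,3-dioxolan-2-yl)pent-3-en-2-one | CC(=O)/C=C/CC1(CCCCC)OCCO1
F8 | step 4 | trans-1-{3-[(2-pentyl-1,3-dioxolan-2-yl)methyl]oxiran-2-yl}ethan-1-one (racemic) | CC(=O)[C@H]1O[C@@H]1CC1(CCCCC)OCCO1
F9 | step 4 | 4-hydroxy-3-[(6-methoxy-1-oxo-3-pentyl-1H-isochromen-8-yl)oxy]-5-(2-pentyl-1,3-dioxolan-2-yl)pentan-2-one (racemic, one diastereomer drawn) | CC(=O)[C@H](Oc1cc(OC)cc2cc(CCCCC)oc(=O)c12)[C@H](O)CC1(CCCCC)OCCO1
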